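**Plan**

Atoms carry the numbers of their positions in the target SMILES (C1 to O26). The retrosynthesis cuts, in this order: the two acetates and the C13 lactol (back to an enol lactone at O12–C13), the oxepane at O8–C9 and C9–C10, the cycloheptane at C18–C24, then C18–C19, C19=C10 and the cyclopropane bonds C6–C20 and C6–C21.
Enabling feature: C9 is a lone CH2 between O8 and the enol-ether carbon C10 inside the oxepane ring C6–C7–O8–C9–C10–C19–C20, so it is one formaldehyde carbon set between the C7 hydroxyl and the α-carbon of a C11 aldehyde.
Forward order of rings: cyclopropane, a temporary δ-lactone (C13–O12–C11) used as a tether, the cycloheptane, the oxepane (key step), and last the dihydropyran as enol lactone and then lactol acetate.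
Stereochemistry: C20 and C21 come from an (S)-diarylprolinol silyl ether catalysed cyclopropanation of an (E)-enal; C19 from an (R)-catalyst Michael addition matched with the cyclopropane bias; C18 and C24 from a chelated samarium Reformatsky closure on a ring enolate; C6 from the cis geometry of the ether closure; C13 from acetylation of the equilibrating lactol.

Key step: step 17

Remark on the chemistry: the stereodescriptors of the SMILES are taken literally. They place C19 and C22 on opposite faces of the cyclopropane (a trans-fused bicyclo[5.1.0]octane) and the C13 acetoxy group trans to the C18–C24 bond; the route is built for this isomer.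

**Route**

Step 1
Reactants: 1 2-methylhexa-1,5-diene; 2 crotonaldehyde
Product: 3 (E)-6-methylhepta-2,6-dienal
Conditions: 2 (3 equiv), second-generation Grubbs catalyst RuCl2(=CHPh)(PCy3)(H2IMes) (2 mol%), CH2Cl2, 40 °C
Reagents that add atoms: none
Why: Olefin cross-metathesis joins the monosubstituted alkene of 1 to the enal with E selectivity, the 1,1-disubstituted alkene being too hindered to take part under these conditions.

Step 2
Reactants: 3 (E)-6-methylhepta-2,6-dienal; 4 diethyl bromomalonate
Product: 5 diethyl (2R,3R)-2-formyl-3-(3-methylbut-3-en-1-yl)cyclopropane-1,1-dicarboxylate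
Conditions: (S)-2-[diphenyl(trimethylsilyloxy)methyl]pyrrolidine (20 mol%), 2,6-lutidine (1.1 equiv), CH2Cl2, 0 °C → rt
Reagents that add atoms: none
Why: Michael-initiated ring closure under iminium–enamine catalysis, in which the bromomalonate adds to C21 of the (E)-iminium ion on the face left open by the (S)-catalyst and the enamine then displaces bromide (3-exo-tet), which sets C21 and C20 and keeps the formyl group and the side chain trans.

Step 3
Reactants: 5 cyclopropane aldehyde diester
Product: 6 [(2R,3R)-3-(3-methylbut-3-en-1-yl)cyclopropane-1,1,2-triyl]trimethanol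
Conditions: LiAlH4 (3 equiv), THF, 0 °C → rt; aq. NaOH work-up
Reagents that add atoms: none
Why: Hydride reduction of the aldehyde and both esters by LiAlH4 should give the triol without touching the alkene or the cyclopropane.

Step 4
Reactants: 6 triol
Product: 7 [(1R,2R)-6,6-dimethyl-2-(3-methylbut-3-en-1-yl)-5,7-dioxaspiro[2.5]octan-1-yl]methanol
Conditions: 2,2-dimethoxypropane, PPTS (cat.), acetone, rt
Reagents that add atoms: 2,2-dimethoxypropane, COC(C)(C)OC
Why: Acid-catalysed isopropylidene acetal formation under equilibrating conditions should select the six-membered 1,3-dioxane on the geminal bis(hydroxymethyl) unit and leave the C19 carbinol free.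

Step 5
Reactants: 7 acetonide alcohol
Product: 8 (1R,2R)-6,6-dimethyl-2-(3-methylbut-3-en-1-yl)-5,7-dioxaspiro[2.5]octane-1-carbaldehyde
Conditions: TEMPO (10 mol%), PhI(OAc)2 (1.1 equiv), CH2Cl2, rt
Reagents that add atoms: none
Why: Nitroxyl-catalysed oxidation of the primary alcohol stops at the aldehyde and tolerates the alkene and the ketal.

Step 6
Reactants: 8 cyclopropane carbaldehyde; 9 (triphenylphosphoranylidene)acetaldehyde
Product: 10 (E)-3-[6,6-dimethyl-2-(3-methylbut-3-en-1-yl)-5,7-dioxaspiro[2.5]octan-1-yl]prop-2-enal (ring carbons configured as in 8)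
Conditions: 9 (1.2 equiv), toluene, 80 °C
Reagents that add atoms: none
Why: Wittig olefination with the stabilised formylmethylene ylide should give the (E)-enal, which places C10 and C11 at their final oxidation levels.

Step 7
Reactants: 10 enal; 11 dimethyl malonate
Product: 12 dimethyl 2-[(1R)-1-(spirocyclic cyclopropyl group of 10)-3-oxopropyl]propanedioate (new centre C19)
Conditions: 11 (2 equiv), (R)-2-{bis[3,5-bis(trifluoromethyl)phenyl](trimethylsilyloxy)methyl}pyrrolidine (10 mol%), EtOH, 0 °C
Reagents that add atoms: none
Why: Iminium-catalysed Michael addition of the malonate to C19, in which the (R)-catalyst exposes the same face that the bisected s-trans vinylcyclopropane conformer leaves open (anti to the quaternary C6), so catalyst and substrate control are matched and set C19.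

Step 8
Reactants: 12 aldehyde malonate
Product: 14 methyl 2-oxo-4-(cyclopropyl group of 10)oxane-3-carboxylate (C18 epimers), via hydroxy malonate 13 (not isolated)
Conditions: NaBH4, MeOH, 0 °C → rt
Reagents that add atoms: none
Why: Borohydride reduction of the aldehyde gives a δ-hydroxy malonate whose alkoxide lactonises onto one of the activated esters, which ties C11 and C13 into the six-membered tether.

Step 9
Reactants: 14 lactone ester
Product: 15 4-[6,6-dimethyl-2-(3-methylbut-3-en-1-yl)-5,7-dioxaspiro[2.5]octan-1-yl]oxan-2-one
Conditions: LiCl, H2O, DMSO, 140 °C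
Reagents that add atoms: none
Why: Krapcho dealkoxycarbonylation removes the extra methyl ester under neutral conditions that the ketal and the alkene should survive.

Step 10
Reactants: 15 δ-lactone
Product: 16 3-bromo-4-[6,6-dimethyl-2-(3-methylbut-3-en-1-yl)-5,7-dioxaspiro[2.5]octan-1-yl]oxan-2-one (C18 epimers)
Conditions: LiN(i-Pr)2, THF, −78 °C; then BrCl2C–CCl2Br, −78 °C
Reagents that add atoms: 1,2-dibromo-1,1,2,2-tetrachloroethane, BrC(Cl)(Cl)C(Cl)(Cl)Br
Why: α-Bromination of the lactone lithium enolate with a positive-bromine donor that does not attack alkenes, done while the ketone is still masked as the isopropenyl group so that C18 is the only enolisable position.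

Step 11
Reactants: 16 bromo lactone
Product: 17 3-bromo-4-[6,6-dimethyl-2-(3-oxobutyl)-5,7-dioxaspiro[2.5]octan-1-yl]oxan-2-one (C18 epimers)
Conditions: O3, CH2Cl2, −78 °C; then Me2S, −78 °C → rt
Reagents that add atoms: ozone, [O-][O+]=O
Why: Ozonolysis of the 1,1-disubstituted alkene unveils the C24 methyl ketone without affecting the bromo lactone or the ketal.

Step 12
Reactants: 17 bromo keto lactone
Product: 18 tricyclic hydroxy lactone (cyclopropane trans-fused and δ-lactone cis-fused to the new cycloheptane; C24 hydroxyl syn to the lactone carbonyl)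
Conditions: SmI2 (2.5 equiv), THF, −78 °C, slow addition of 17 at high dilution; aq. NH4Cl
Reagents that add atoms: none
Why: Intramolecular samarium Reformatsky reaction, in which divalent samarium reduces the C18–Br bond to a trivalent samarium lactone enolate that attacks the tethered ketone on the ring face carrying the C20 tether (cis fusion, sets C18) through a chelate between enolate oxygen and ketone oxygen (hydroxyl syn to the lactone carbonyl, sets C24).

Step 13
Reactants: 18 hydroxy lactone
Product: 19 triethylsilyl ether of 18
Conditions: Et3SiOTf, 2,6-lutidine, CH2Cl2, −78 → 0 °C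
Reagents that add atoms: triethylsilyl trifluoromethanesulfonate, CC[Si](CC)(CC)OS(=O)(=O)C(F)(F)F
Why: Silylation of the tertiary alcohol with a silyl triflate and a hindered base avoids an alkoxide (no retro-aldol) and blocks O26 for the later ether closure, the ketal being inert to this reagent pair.

Step 14
Reactants: 19 silylated lactone
Product: 21 allyl ester with a 2-hydroxyethyl group on C19, via lithium carboxylate 20 (not isolated)
Conditions: LiOH (1.1 equiv), THF/H2O, rt; concentrate; then allyl bromide, DMF, rt
Reagents that add atoms: lithium hydroxide, [Li+].[OH-]; allyl bromide, C=CCBr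
Why: Saponification of the strained δ-lactone followed by O-alkylation of the carboxylate traps the open form as an ester that can later be cleaved under neutral conditions, and the crude hydroxy ester is oxidised at once to forestall relactonisation.

Step 15
Reactants: 21 hydroxy allyl ester
Product: 22 aldehyde allyl ester (acetonide retained)
Conditions: TEMPO (10 mol%), PhI(OAc)2 (1.1 equiv), CH2Cl2, rt
Reagents that add atoms: none
Why: Nitroxyl-catalysed oxidation converts the only free primary alcohol into the C11 aldehyde.

Step 16
Reactants: 22 aldehyde acetonide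
Product: 23 bicyclic aldehyde ester diol (both hydroxymethyl groups on C6 free, C24 silyl ether retained)
Conditions: AcOH/THF/H2O (3:1:1), 40 °C
Reagents that add atoms: none
Why: Mild aqueous acid hydrolysis of the isopropylidene ketal should be much faster than cleavage of the hindered tertiary triethylsilyl ether and does not acetalise the aldehyde.

Step 17
Reactants: 23 aldehyde ester diol; 24 formaldehyde
Product: 26 oxepane-fused aldehyde ester (C10 epimers), via α-methylene aldehyde 25 (not isolated)
Conditions: 24 (37% aq., 3 equiv), pyrrolidine (20 mol%), EtCO2H (20 mol%), i-PrOH, 45 °C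
Reagents that add atoms: none
Why: Pyrrolidine condenses with the C11 aldehyde to an enamine at C10, which undergoes Mannich addition to formaldehyde and loses the amine to give the 2-substituted acrolein 25. The C7 hydroxyl then adds to C9 of 25, activated as its iminium ion, and hydrolysis returns the catalyst and the aldehyde. The closest known reactions are the amine/acid-catalysed α-methylenation of aldehydes with aqueous formaldehyde and the iminium-activated intramolecular oxa-Michael addition to enals. The oxepane closes in a 7-endo-trig mode. The new stereocentre at C10 arises by protonation of the product enamine and is left uncontrolled because it becomes sp2 in step 19. The step needs C10 and not C18 to be methylenated, which holds because C18 is a methine next to an ester and forms no enamine, and it needs O8 to be the adding oxygen, which holds because only the hydroxymethyl group cis to C19 on the cyclopropane reaches C9 without a trans ring fusion while the tertiary oxygen is silylated.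

Step 18
Reactants: 26 oxepane aldehyde allyl ester
Product: 27 oxepane aldehyde carboxylic acid (C10 epimers)
Conditions: Pd(PPh3)4 (5 mol%), N-methylaniline, THF, rt
Reagents that add atoms: none
Why: Tsuji–Trost deallylation with zerovalent palladium and a weakly basic amine scavenger frees the hindered acid without hydroxide, so the β-alkoxy aldehyde is not exposed to retro-Michael conditions.

Step 19
Reactants: 27 aldehyde acid
Product: 28 enol lactone with C5 acetate and C24 triethylsilyl ether
Conditions: Ac2O, NaOAc, 80 °C
Reagents that add atoms: acetic anhydride, CC(=O)OC(C)=O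
Why: Enol lactonisation through the mixed anhydride, in which the aldehyde enol oxygen is acylated intramolecularly to close the dihydropyranone (C10 becomes sp2, O12–C13 formed) while the C5 hydroxyl is acetylated.

Step 20
Reactants: 28 silylated enol lactone
Product: 29 enol lactone with free C24 hydroxyl
Conditions: HF·pyridine, pyridine, THF, 0 °C → rt
Reagents that add atoms: none
Why: Fluoride-mediated desilylation under buffered acidic conditions frees the tertiary alcohol while the base-sensitive enol lactone and the acetate stay intact.

Step 21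
Reactants: 29 hydroxy enol lactone
Product: 30 lactol triol (C13 anomers)
Conditions: i-Bu2AlH (4 equiv), CH2Cl2, −78 °C; aq. potassium sodium tartrate work-up
Reagents that add atoms: none
Why: Partial reduction of the lactone by i-Bu2AlH stops at the aluminium hemiacetal at low temperature and gives the lactol on work-up, while the same reagent cleaves the C5 acetate, which is restored in the next step.

Step 22
Reactants: 30 lactol triol
Product: 31 target compound
Conditions: Ac2O, pyridine, CH2Cl2, 0 °C → rt
Reagents that add atoms: acetic anhydride, CC(=O)OC(C)=O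
Why: Acetylation esterifies the primary C5 hydroxyl and the lactol hydroxyl but not the tertiary C24 hydroxyl, and the equilibrating lactol should be trapped mainly as the pseudoaxial acetate on the convex face, trans to the C18–C24 bond, which is the C13 configuration of the target.

**Compound list**

1 | 2-methylhexa-1,5-diene | C=C(C)CCC=C | starting material
2 | crotonaldehyde | C/C=C/C=O | starting material
3 | (E)-6-methylhepta-2,6-dienal | C=C(C)CC/C=C/C=O | intermediate
4 | diethyl bromomalonate | CCOC(=O)C(Br)C(=O)OCC | starting material
5 | diethyl (2R,3R)-2-formyl-3-(3-methylbut-3-en-1-yl)cyclopropane-1,1-dicarboxylate | CCOC(=O)C1(C(=O)OCC)[C@H](C=O)[C@H]1CCC(C)=C | intermediate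
6 | [(2R,3R)-3-(3-methylbut-3-en-1-yl)cyclopropane-1,1,2-triyl]trimethanol | OCC1(CO)[C@H](CO)[C@H]1CCC(C)=C | intermediate
7 | [(1R,2R)-6,6-dimethyl-2-(3-methylbut-3-en-1-yl)-5,7-dioxaspiro[2.5]octan-1-yl]methanol | CC1(C)OCC2(CO1)[C@H](CO)[C@H]2CCC(C)=C | intermediate
8 | (1R,2R)-6,6-dimethyl-2-(3-methylbut-3-en-1-yl)-5,7-dioxaspiro[2.5]octane-1-carbaldehyde | CC1(C)OCC2(CO1)[C@H](C=O)[C@H]2CCC(C)=C | intermediate
9 | (triphenylphosphoranylidene)acetaldehyde | O=CC=P(c1ccccc1)(c1ccccc1)c1ccccc1 | starting material
10 | (E)-3-[6,6-dimethyl-2-(3-methylbut-3-en-1-yl)-5,7-dioxaspiro[2.5]octan-1-yl]prop-2-enal | CC1(C)OCC2(CO1)[C@H](/C=C/C=O)[C@H]2CCC(C)=C | intermediate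
11 | dimethyl malonate | COC(=O)CC(=O)OC | starting material
12 | dimethyl 2-[(1R)-3-oxo-1-(spirocyclic cyclopropyl)propyl]propanedioate (C19 set) | CC1(C)OCC2(CO1)[C@H]([C@@H](CC=O)C(C(=O)OC)C(=O)OC)[C@H]2CCC(C)=C | intermediate
13 | dimethyl 2-[3-hydroxy-1-(spirocyclic cyclopropyl)propyl]propanedioate | CC1(C)OCC2(CO1)[C@H]([C@@H](CCO)C(C(=O)OC)C(=O)OC)[C@H]2CCC(C)=C | intermediate (not isolated)
14 | methyl 2-oxo-4-(spirocyclic cyclopropyl)oxane-3-carboxylate, C18 epimers | CC1(C)OCC2(CO1)[C@H]([C@H]3CCOC(=O)C3C(=O)OC)[C@H]2CCC(C)=C | intermediate
15 | 4-[6,6-dimethyl-2-(3-methylbut-3-en-1-yl)-5,7-dioxaspiro[2.5]octan-1-yl]oxan-2-one | CC1(C)OCC2(CO1)[C@H]([C@H]3CCOC(=O)C3)[C@H]2CCC(C)=C | intermediate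
16 | 3-bromo derivative of 15, C18 epimers | CC1(C)OCC2(CO1)[C@H]([C@H]3CCOC(=O)C3Br)[C@H]2CCC(C)=C | intermediate
17 | 3-bromo-4-[6,6-dimethyl-2-(3-oxobutyl)-5,7-dioxaspiro[2.5]octan-1-yl]oxan-2-one, C18 epimers | CC1(C)OCC2(CO1)[C@H]([C@H]3CCOC(=O)C3Br)[C@H]2CCC(C)=O | intermediate
18 | tricyclic hydroxy lactone: bicyclo[5.1.0]octane core (trans-fused cyclopropane), cis-fused δ-lactone, C24 methyl carbinol, spiro acetonide on C6 | CC1(C)OCC2(CO1)[C@@H]3[C@H]4CCOC(=O)[C@H]4[C@@](C)(O)CC[C@@H]23 | intermediate
19 | C24 triethylsilyl ether of 18 | CC1(C)OCC2(CO1)[C@@H]3[C@H]4CCOC(=O)[C@H]4[C@@](C)(O[Si](CC)(CC)CC)CC[C@@H]23 | intermediate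
20 | lithium carboxylate from lactone opening (C19 bears CH2CH2OH, C18 bears CO2Li) | CC1(C)OCC2(CO1)[C@@H]3[C@@H](CCO)[C@@H](C([O-])=O)[C@@](C)(O[Si](CC)(CC)CC)CC[C@@H]23.[Li+] | intermediate (not isolated)
21 | allyl ester of the hydroxy acid (C19 CH2CH2OH, C18 CO2allyl) | CC1(C)OCC2(CO1)[C@@H]3[C@@H](CCO)[C@@H](C(=O)OCC=C)[C@@](C)(O[Si](CC)(CC)CC)CC[C@@H]23 | intermediate
22 | aldehyde allyl ester (C19 CH2CHO), acetonide retained | CC1(C)OCC2(CO1)[C@@H]3[C@@H](CC=O)[C@@H](C(=O)OCC=C)[C@@](C)(O[Si](CC)(CC)CC)CC[C@@H]23 | intermediate
23 | bicyclic aldehyde ester diol lacking C9 (key-step precursor): C6 carries two CH2OH, C19 CH2CHO, C18 CO2allyl, C24 methyl and OSiEt3 | OCC1(CO)[C@@H]2[C@@H](CC=O)[C@@H](C(=O)OCC=C)[C@@](C)(O[Si](CC)(CC)CC)CC[C@@H]12 | intermediate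
24 | formaldehyde | C=O | starting material
25 | α-methylene aldehyde (C19 bears C(=CH2)CHO) | OCC1(CO)[C@@H]2[C@@H](C(=C)C=O)[C@@H](C(=O)OCC=C)[C@@](C)(O[Si](CC)(CC)CC)CC[C@@H]12 | intermediate (not isolated)
26 | oxepane-fused aldehyde allyl ester (key-step product): ring C6–C7–O8–C9–C10–C19–C20, CHO on C10 (epimers), C5 hydroxyl free | OC[C@@]12COCC(C=O)[C@@H]3[C@@H]1[C@H]2CC[C@](C)(O[Si](CC)(CC)CC)[C@@H]3C(=O)OCC=C | intermediate
27 | oxepane aldehyde carboxylic acid, C10 epimers | OC[C@@]12COCC(C=O)[C@@H]3[C@@H]1[C@H]2CC[C@](C)(O[Si](CC)(CC)CC)[C@@H]3C(=O)O | intermediate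
28 | enol lactone (C10=C11–O12–C13=O) with C5 acetate and C24 OSiEt3 | CC(=O)OC[C@@]12COCC3=COC(=O)[C@@H]4[C@H]3[C@@H]1[C@H]2CC[C@]4(C)O[Si](CC)(CC)CC | intermediate
29 | enol lactone with C5 acetate and free C24 hydroxyl | CC(=O)OC[C@@]12COCC3=COC(=O)[C@@H]4[C@H]3[C@@H]1[C@H]2CC[C@]4(C)O | intermediate
30 | lactol triol (C5 OH, C13 OH as anomers, C24 OH) | OC[C@@]12COCC3=COC(O)[C@@H]4[C@H]3[C@@H]1[C@H]2CC[C@]4(C)O | intermediate
31 | CNP0250836.2 (C5 and C13 diacetate, C24 tertiary alcohol) | CC(=O)OC[C@@]12COCC3=CO[C@H](OC(C)=O)[C@@H]4[C@H]3[C@@H]1[C@H]2CC[C@]4(C)O | target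

**Summary**

Total step count: 22. Longest linear sequence: 22 steps (from 1 and 2 to 31).

Steps most likely to fail:

Step 12. The closure has to build the strained trans-fused bicyclo[5.1.0]octane, so the samarium enolate may be protonated before it cyclises, or the aldolate may reopen by retro-aldol cleavage. The fallback sets out from 17 and returns to the route at 18. Treatment of 17 with LiN(SiMe3)2 in THF at −78 °C should deprotonate the α-bromo lactone; the anion adds to the ketone and the aldolate displaces bromide (intramolecular Darzens condensation), an irreversible closure that should give the glycidic lactone F1 with the epoxide oxygen on C24 anti to the departed bromide. Reductive opening of the Cα–O bond of the glycidic lactone F1 with SmI2 in THF/MeOH then gives the β-hydroxy lactone 18, its C18 centre being set by protonation of the samarium enolate from the convex face.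

Step 17. The cascade may stall at the α-methylene aldehyde because the 7-endo oxa-Michael addition is slow or reverses. The fallback sets out from 23 and returns at 26; it forms the ether by reduction of a lactol instead of by conjugate addition. Hydroxymethylation of 23 with aqueous formaldehyde under diarylprolinol silyl ether catalysis in pH 7 buffer (aldol stage without dehydration) should give the α-hydroxymethyl aldehyde F2. Reductive etherification of the α-hydroxymethyl aldehyde F2 with Et3SiH and Me3SiOTf in CH2Cl2 at −78 °C, through the seven-membered lactol formed with the cis hydroxymethyl group, should give the oxepane diol F3. Oxidation of the oxepane diol F3 with TEMPO and PhI(OAc)2, which prefers the unhindered carbinol over the neopentyl C5 carbinol, gives 26. In this variant the formaldehyde carbon ends as the aldehyde carbon and the former aldehyde carbon as the ether CH2, so the constitution of 26 is unchanged.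

Step 7. Conjugate addition to the hindered β-cyclopropyl iminium ion may be too slow, so that the enal is consumed by side reactions or the catalyst is lost. The fallback sets out from 10 and returns at 15; it sets C19 by a sigmatropic shift. Luche reduction of 10 (NaBH4, CeCl3·7H2O, MeOH) gives the allylic alcohol F4. Johnson–Claisen rearrangement of the allylic alcohol F4 with trimethyl orthoacetate and catalytic propionic acid at 130 °C should form the C19–C18 bond on the face anti to C6 and give the vinyl ester F5. Selective hydroboration of the vinyl group of the vinyl ester F5 with disiamylborane and oxidation with NaBO3 gives the hydroxy ester F6. Lactonisation of the hydroxy ester F6 (PPTS, toluene, 60 °C) gives 15.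

Further compounds
F1 | step 12 | glycidic lactone (epoxide across C18–C24, drawn as expected from anti displacement of bromide) | CC1(C)OCC2(CO1)[C@@H]3[C@H]4CCOC(=O)[C@@]45O[C@@]5(C)CC[C@@H]23
F2 | step 17 | α-hydroxymethyl aldehyde (C10 bears CHO and CH2OH, C10 epimers) | OCC1(CO)[C@@H]2[C@@H](C(CO)C=O)[C@@H](C(=O)OCC=C)[C@@](C)(O[Si](CC)(CC)CC)CC[C@@H]12
F3 | step 17 | oxepane diol (C10 bears CH2OH, C10 epimers) | OC[C@@]12COCC(CO)[C@@H]3[C@@H]1[C@H]2CC[C@](C)(O[Si](CC)(CC)CC)[C@@H]3C(=O)OCC=C
F4 | step 7 | (E)-allylic alcohol from 10 | CC1(C)OCC2(CO1)[C@H](/C=C/CO)[C@H]2CCC(C)=C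
F5 | step 7 | methyl ester with vinyl and CH2CO2Me on C19 | CC1(C)OCC2(CO1)[C@H]([C@@H](C=C)CC(=O)OC)[C@H]2CCC(C)=C
F6 | step 7 | hydroxy ester with CH2CH2OH and CH2CO2Me on C19 | CC1(C)OCC2(CO1)[C@H]([C@@H](CCO)CC(=O)OC)[C@H]2CCC(C)=C
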